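The 14-membered ring is numbered from the stereocentre C1 through the Z olefin C3=C4, the hydroxymethyl-bearing olefin C7=C8 and the E olefin C11=C12 to C14. It is opened between the methyl-bearing vinylic carbon C12 and the methylene C13. The key step exploits the saturated C13–C14 bridge between C12 and C1: carried as a vinyl group on C1, it is hydroborated at C13 with 9-BBN and the alkylborane is coupled in the same flask with an (E)-iodoalkene at C12 (intramolecular B-alkyl Suzuki–Miyaura reaction), closing the ring with retention of the C11=C12 geometry. The precursor is an acyclic vinyl iodo ester assembled from neryl acetate by Wittig olefination and Evans alkylation.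

Key step: step 15

Remark on numbering: C15–C19 are the side-chain carbons counted outwards from C1 (C15 bears a methyl group, C19 is the terminal CMe2 carbon); the same atom numbers are used for all acyclic precursors.

Step 1
Reactants: 1 pent-3-yn-1-ol
Product: 3 (E)-4-iodopent-3-en-1-ol, via alkenylzirconocene 2 (not isolated)
Conditions: Cp2Zr(H)Cl (2.5 equiv), THF, 0 to 40 °C; then I2, 0 °C
Reagents that add atoms: iodine, II
Why: Syn hydrozirconation of the internal alkyne with equilibration should place zirconium on the less hindered, methyl-bearing carbon, and iodinolysis with retention then gives the (E)-2-iodoalkene (hydrozirconation–iodination).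

Step 2
Reactants: 3 (E)-4-iodopent-3-en-1-ol
Product: 4 (E)-2,5-diiodopent-2-ene
Conditions: I2, PPh3, imidazole, CH2Cl2, 0 °C
Reagents that add atoms: iodine, II
Why: Appel-type iodination converts the primary alcohol into the primary iodide while the alkenyl iodide is inert.

Step 3
Reactants: 4 (E)-2,5-diiodopent-2-ene; 5 methyl (triphenylphosphoranylidene)acetate (2.1 equiv)
Product: 7 methyl (5E)-6-iodo-2-(triphenylphosphoranylidene)hept-5-enoate, via phosphonium iodide 6 (not isolated)
Conditions: MeCN, 80 °C; the phosphonium salt of 5 is filtered off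
Reagents that add atoms: none
Why: C-alkylation of the stabilised ylide occurs only at the sp3 C–I bond, and the second equivalent of 5 deprotonates salt 6 (transylidation) to give the α-substituted ylide.

Step 4
Reactants: 8 neryl acetate
Product: 10 (2Z)-3-methyl-6-oxohex-2-en-1-yl acetate, via ozonide 9 (not isolated)
Conditions: O3 (1.0 equiv), CH2Cl2, −78 °C; then Me2S, −78 °C to rt
Reagents that add atoms: ozone, [O-][O+]=O
Why: Chemoselective ozonolysis should cleave the electron-rich distal olefin, because the olefin next to the allylic acetate is deactivated, so the Z olefin (future C3=C4) is kept.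

Step 5
Reactants: 10 (2Z)-3-methyl-6-oxohex-2-en-1-yl acetate; 7 methyl (5E)-6-iodo-2-(triphenylphosphoranylidene)hept-5-enoate
Product: 11 methyl (2E,6Z)-8-acetoxy-2-[(3E)-4-iodopent-3-en-1-yl]-6-methylocta-2,6-dienoate
Conditions: toluene, 80 °C
Reagents that add atoms: none
Why: The Wittig reaction of an α-substituted stabilised ylide with an aldehyde is E-selective (ester trans to the C6 chain), which sets the C7=C8 geometry with C6 and C9 cis as required.

Step 6
Reactants: 11 methyl (2E,6Z)-8-acetoxy-2-[(3E)-4-iodopent-3-en-1-yl]-6-methylocta-2,6-dienoate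
Product: 12 methyl (2E,6Z)-8-hydroxy-2-[(3E)-4-iodopent-3-en-1-yl]-6-methylocta-2,6-dienoate
Conditions: K2CO3 (cat.), MeOH, 0 °C
Reagents that add atoms: none
Why: Base-catalysed methanolysis removes the acetate, and exchange at the methyl ester is degenerate.

Step 7
Reactants: 12 methyl (2E,6Z)-8-hydroxy-2-[(3E)-4-iodopent-3-en-1-yl]-6-methylocta-2,6-dienoate
Product: 13 methyl (2E,6Z)-8-bromo-2-[(3E)-4-iodopent-3-en-1-yl]-6-methylocta-2,6-dienoate
Conditions: CBr4, PPh3, CH2Cl2, −20 to 0 °C; used crude
Reagents that add atoms: carbon tetrabromide, BrC(Br)(Br)Br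
Why: Appel bromination proceeds by SN2 at the primary allylic carbon under neutral conditions and should keep the Z geometry.

Step 8
Reactants: 14 but-3-yn-1-ol; 15 prenyl bromide (1-bromo-3-methylbut-2-ene)
Product: 17 (3E)-3,7-dimethylocta-3,6-dien-1-ol, via alkenylalane 16 (not isolated)
Conditions: AlMe3 (3 equiv), Cp2ZrCl2 (25 mol %), CH2Cl2, 0 °C to rt; then 15, Pd(PPh3)4 (5 mol %), THF, rt
Reagents that add atoms: trimethylaluminium, C[Al](C)C
Why: Negishi carboalumination adds methyl and aluminium syn across the alkyne (methyl internal), and palladium-catalysed coupling of the alkenylalane with the unsubstituted terminus of the allylic bromide with retention gives the E trisubstituted skipped diene.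

Step 9
Reactants: 17 (3E)-3,7-dimethylocta-3,6-dien-1-ol
Product: 19 (3E)-3,7-dimethylocta-3,6-dienoic acid, via aldehyde 18 (not isolated)
Conditions: TEMPO (20 mol %), PhI(OAc)2 (2.2 equiv), MeCN/H2O, rt
Reagents that add atoms: water, O
Why: Oxoammonium oxidation of the primary alcohol through the aldehyde hydrate gives the acid under near-neutral conditions that should leave the β,γ-olefin in place.

Step 10
Reactants: 19 (3E)-3,7-dimethylocta-3,6-dienoic acid; 20 (R)-4-benzyloxazolidin-2-one
Product: 22 (4R)-4-benzyl-3-[(3E)-3,7-dimethylocta-3,6-dienoyl]oxazolidin-2-one, via mixed pivalic anhydride 21 (not isolated)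
Conditions: t-BuCOCl, Et3N, THF, −20 °C; then LiCl, 20, −20 °C to rt
Reagents that add atoms: none
Why: N-Acylation of the oxazolidinone through the mixed anhydride with LiCl activation is mild enough for a β,γ-unsaturated acid.

Step 11
Reactants: 22 (4R)-4-benzyl-3-[(3E)-3,7-dimethylocta-3,6-dienoyl]oxazolidin-2-one (1.3 equiv); 13 methyl (2E,6Z)-8-bromo-2-[(3E)-4-iodopent-3-en-1-yl]-6-methylocta-2,6-dienoate
Product: 24 methyl (2E,6Z,9R,10E)-9-{[(4R)-4-benzyl-2-oxo-1,3-oxazolidin-3-yl]carbonyl}-2-[(3E)-4-iodopent-3-en-1-yl]-6,10,14-trimethylpentadeca-2,6,10,13-tetraenoate, via sodium enolate 23 (not isolated)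
Conditions: NaN(SiMe3)2, THF, −78 °C; then 13, −78 to −30 °C
Reagents that add atoms: none
Why: Evans alkylation of the chelated Z enolate occurs at the α-carbon on the face opposite the benzyl group, which sets C1 (R, the configuration of the target), while SN2 at the allylic bromide keeps the Z olefin.

Step 12
Reactants: 24 alkylated imide
Product: 25 methyl (2E,6Z,9R,10E)-9-(hydroxymethyl)-2-[(3E)-4-iodopent-3-en-1-yl]-6,10,14-trimethylpentadeca-2,6,10,13-tetraenoate
Conditions: LiBH4 (1.5 equiv), MeOH (1.5 equiv), Et2O, 0 °C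
Reagents that add atoms: none
Why: Reductive cleavage of the auxiliary by LiBH4 is faster at the imide carbonyl than at the conjugated methyl ester and should give the primary alcohol without touching C1.

Step 13
Reactants: 25 primary alcohol
Product: 26 methyl (2E,6Z,9R,10E)-9-formyl-2-[(3E)-4-iodopent-3-en-1-yl]-6,10,14-trimethylpentadeca-2,6,10,13-tetraenoate
Conditions: Dess–Martin periodinane, NaHCO3, CH2Cl2, 0 °C; used at once
Reagents that add atoms: none
Why: Buffered Dess–Martin oxidation is non-basic and should deliver the α-alkenyl aldehyde without enolisation at C1.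

Step 14
Reactants: 26 aldehyde
Product: 27 methyl (2E,6Z,9S,10E)-9-ethenyl-2-[(3E)-4-iodopent-3-en-1-yl]-6,10,14-trimethylpentadeca-2,6,10,13-tetraenoate
Conditions: Zn, CH2Br2, TiCl4 (reagent pre-formed), THF/CH2Cl2, 0 °C
Reagents that add atoms: dibromomethane, BrCBr
Why: Takai–Lombardo methylenation uses a non-basic gem-dimetallic reagent that converts the epimerisable aldehyde into the vinyl group (C14=C13) and spares the ester; C1 is unchanged in space and its descriptor becomes S only through the priority change.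

Step 15
Reactants: 27 vinyl iodo ester
Product: 29 methyl ester of the target ring (14-membered ring, C1 R, 3Z,7E,11E, CO2Me on C8, side chain on C1), via B-alkyl-9-BBN 28 (not isolated)
Conditions: 9-BBN (1.2 equiv), THF, 0 °C to rt; then slow addition to PdCl2(dppf) (20 mol %), AsPh3 (40 mol %), Cs2CO3 (3 equiv), DMF/THF/H2O, 2 mM, rt to 45 °C
Reagents that add atoms: none
Why: 9-BBN adds anti-Markovnikov to the only monosubstituted olefin and puts boron on C13; zerovalent palladium then inserts into the C12–I bond with retention, the hydroxo-borate transfers the primary alkyl group, and reductive elimination forms C12–C13. The closest known reaction type is the intramolecular B-alkyl Suzuki–Miyaura macrocyclisation of an ω-alkenyl (E)-2-iodoalkene. The 14-membered carbocycle is closed by sp3–sp2 cross-coupling through a 15-membered palladacycle, a head-to-tail macrocyclisation run at high dilution with slow addition of the borane. No stereocentre is created: C1 is not involved and the C11=C12 geometry is carried over unchanged from the iodoalkene. The step needs chemoselective hydroboration (secured by the steric demand of 9-BBN towards the five trisubstituted olefins) and ring closure in preference to oligomerisation (secured by dilution and by the two cis-configured turns at C3=C4 and C7=C8 that fold the chain).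

Step 16
Reactants: 29 macrocyclic methyl ester
Product: 30 target alcohol (14-membered ring, C1 R, 3Z,7E,11E, CH2OH on C8, (E)-6-methylhepta-2,5-dien-2-yl on C1)
Conditions: i-Bu2AlH (2.5 equiv), CH2Cl2, −78 °C; aqueous potassium sodium tartrate
Reagents that add atoms: none
Why: 1,2-Reduction of the α,β-unsaturated methyl ester by i-Bu2AlH gives the allylic alcohol without changing olefin geometry or C1.

Compound list
1 | pent-3-yn-1-ol | CC#CCCO | starting material
2 | O,C-bis(chlorozirconocene) adduct of (E)-pent-3-en-1-ol, Zr on C4 cis to H-3 | C/C(=C\CCO[Zr](Cl)(C1C=CC=C1)C1C=CC=C1)[Zr](Cl)(C1C=CC=C1)C1C=CC=C1 | intermediate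
3 | (E)-4-iodopent-3-en-1-ol | C/C(I)=C\CCO | intermediate
4 | (E)-2,5-diiodopent-2-ene | C/C(I)=C\CCI | intermediate
5 | methyl (triphenylphosphoranylidene)acetate | COC(=O)C=P(c1ccccc1)(c1ccccc1)c1ccccc1 | starting material
6 | [(5E)-6-iodo-1-methoxy-1-oxohept-5-en-2-yl]triphenylphosphonium iodide | COC(=O)C(CC/C=C(\C)I)[P+](c1ccccc1)(c1ccccc1)c1ccccc1.[I-] | intermediate
7 | methyl (5E)-6-iodo-2-(triphenylphosphoranylidene)hept-5-enoate | COC(=O)C(CC/C=C(\C)I)=P(c1ccccc1)(c1ccccc1)c1ccccc1 | intermediate
8 | neryl acetate, (2Z)-3,7-dimethylocta-2,6-dien-1-yl acetate | CC(=O)OC/C=C(/C)CCC=C(C)C | starting material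
9 | ozonide (1,2,4-trioxolane) of the distal olefin of neryl acetate | CC(=O)OC/C=C(/C)CCC1OOC(C)(C)O1 | intermediate
10 | (2Z)-3-methyl-6-oxohex-2-en-1-yl acetate | CC(=O)OC/C=C(/C)CCC=O | intermediate
11 | methyl (2E,6Z)-8-acetoxy-2-[(3E)-4-iodopent-3-en-1-yl]-6-methylocta-2,6-dienoate | CC(=O)OC/C=C(/C)CC/C=C(/C(=O)OC)CC/C=C(\C)I | intermediate
12 | methyl (2E,6Z)-8-hydroxy-2-[(3E)-4-iodopent-3-en-1-yl]-6-methylocta-2,6-dienoate | OC/C=C(/C)CC/C=C(/C(=O)OC)CC/C=C(\C)I | intermediate
13 | methyl (2E,6Z)-8-bromo-2-[(3E)-4-iodopent-3-en-1-yl]-6-methylocta-2,6-dienoate | BrC/C=C(/C)CC/C=C(/C(=O)OC)CC/C=C(\C)I | intermediate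
14 | but-3-yn-1-ol | C#CCCO | starting material
15 | prenyl bromide, 1-bromo-3-methylbut-2-ene | CC(C)=CCBr | starting material
16 | dimethylaluminium alkoxide of (E)-4-(dimethylalumanyl)-3-methylbut-3-en-1-ol | C[Al](C)OCC/C(C)=C/[Al](C)C | intermediate
17 | (3E)-3,7-dimethylocta-3,6-dien-1-ol | CC(C)=CC/C=C(\C)CCO | intermediate
18 | (3E)-3,7-dimethylocta-3,6-dienal | CC(C)=CC/C=C(\C)CC=O | intermediate
19 | (3E)-3,7-dimethylocta-3,6-dienoic acid | CC(C)=CC/C=C(\C)CC(=O)O | intermediate
20 | (R)-4-benzyloxazolidin-2-one | O=C1N[C@H](Cc2ccccc2)CO1 | starting material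
21 | (3E)-3,7-dimethylocta-3,6-dienoic pivalic anhydride | CC(C)=CC/C=C(\C)CC(=O)OC(=O)C(C)(C)C | intermediate
22 | (4R)-4-benzyl-3-[(3E)-3,7-dimethylocta-3,6-dienoyl]oxazolidin-2-one | CC(C)=CC/C=C(\C)CC(=O)N1C(=O)OC[C@H]1Cc1ccccc1 | intermediate
23 | sodium Z enolate of imide 22 | [Na+].[O-]/C(=C\C(C)=C\CC=C(C)C)N1C(=O)OC[C@H]1Cc1ccccc1 | intermediate
24 | methyl (2E,6Z,9R,10E)-9-{[(4R)-4-benzyl-2-oxo-1,3-oxazolidin-3-yl]carbonyl}-2-[(3E)-4-iodopent-3-en-1-yl]-6,10,14-trimethylpentadeca-2,6,10,13-tetraenoate | CC(C)=CC/C=C(\C)[C@H](C(=O)N1C(=O)OC[C@H]1Cc1ccccc1)C/C=C(/C)CC/C=C(/C(=O)OC)CC/C=C(\C)I | intermediate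
25 | methyl (2E,6Z,9R,10E)-9-(hydroxymethyl)-2-[(3E)-4-iodopent-3-en-1-yl]-6,10,14-trimethylpentadeca-2,6,10,13-tetraenoate | CC(C)=CC/C=C(\C)[C@H](CO)C/C=C(/C)CC/C=C(/C(=O)OC)CC/C=C(\C)I | intermediate
26 | methyl (2E,6Z,9R,10E)-9-formyl-2-[(3E)-4-iodopent-3-en-1-yl]-6,10,14-trimethylpentadeca-2,6,10,13-tetraenoate | CC(C)=CC/C=C(\C)[C@H](C=O)C/C=C(/C)CC/C=C(/C(=O)OC)CC/C=C(\C)I | intermediate
27 | methyl (2E,6Z,9S,10E)-9-ethenyl-2-[(3E)-4-iodopent-3-en-1-yl]-6,10,14-trimethylpentadeca-2,6,10,13-tetraenoate | CC(C)=CC/C=C(\C)[C@H](C=C)C/C=C(/C)CC/C=C(/C(=O)OC)CC/C=C(\C)I | intermediate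
28 | B-alkyl-9-BBN from 27: the ethenyl group is converted into 2-(9-borabicyclo[3.3.1]nonan-9-yl)ethyl, same configuration in space | CC(C)=CC/C=C(\C)[C@H](CCB1C2CCCC1CCC2)C/C=C(/C)CC/C=C(/C(=O)OC)CC/C=C(\C)I | intermediate
29 | macrocyclic methyl ester: target ring (C1 R, 3Z,7E,11E) with CO2Me on C8 in place of CH2OH | CC(C)=CC/C=C(\C)[C@H]1C/C=C(/C)CC/C=C(/C(=O)OC)CC/C=C(\C)CC1 | intermediate
30 | target: 14-membered ring, C1 (R) bearing (E)-6-methylhepta-2,5-dien-2-yl, C3=C4 Z with 4-methyl, C7=C8 E with 8-hydroxymethyl, C11=C12 E with 12-methyl | CC(C)=CC/C=C(\C)[C@H]1C/C=C(/C)CC/C=C(/CO)CC/C=C(\C)CC1 | target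

Total step count: 16. Longest linear sequence: 12 steps (steps 1, 2, 3, 5, 6, 7, 11, 12, 13, 14, 15, 16).

Steps most likely to fail

Step 15. The risk is that intermolecular coupling (oligomerisation), protodeboronation or β-hydride elimination outpaces the slow transfer of the primary alkyl group from boron to the hindered alkenylpalladium. The fallback sets out from 27 and comes back to the route at 29, and it closes the same C12–C13 bond with an organozinc instead of an organoboron nucleophile. Hydroboration of 27 with 9-BBN followed by oxidation with NaBO3·4H2O should give the 9-(2-hydroxyethyl) analogue of 27 F1. Iodination with I2, PPh3 and imidazole should then give the 9-(2-iodoethyl) analogue of 27 F2. Zinc dust with LiCl in THF at 40 °C should insert only into the sp3 C–I bond to give the alkylzinc iodide F3, which is not isolated. Slow addition of F3 to Pd(PPh3)4 in THF/NMP at 50 °C at high dilution (intramolecular Negishi coupling, retention at the iodoalkene) should give 29.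

Step 14. The risk is enolisation of the α-alkenyl aldehyde through its dienol before or during methylenation, which would erode the configuration at C1 or move the C15=C16 olefin into conjugation. The fallback sets out from 25 and comes back at 27, and it never passes through the aldehyde. Mitsunobu thioetherification of 25 with 1-phenyl-1H-tetrazole-5-thiol (PPh3, DIAD, THF) should give the tetrazolyl sulfide F4. Oxidation with H2O2 and catalytic (NH4)6Mo7O24·4H2O in EtOH should give the tetrazolyl sulfone F5. Deprotonation of F5 with KN(SiMe3)2 at −78 °C and trapping with monomeric formaldehyde (Julia–Kocienski methylenation; the carbanion sits on C14 and leaves the C1–H bond untouched) should give 27.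

Step 11. The risk is alkylation at the γ-carbon (C16) of the extended enolate, insufficient facial discrimination, or decay of the sodium enolate before the allylic bromide is consumed. The fallback sets out from 19 and 13 and comes back at 25, and it replaces the covalent auxiliary by a non-covalent chiral base acting on a dianion. Double deprotonation of acid 19 with a C2-symmetric chiral dilithium amide (tetramine base with n-BuLi, THF, 0 °C) gives the enediolate, whose charge is concentrated at the α-carbon. Alkylation with 13 at −78 °C, using the enantiomer of the base that gives the (R) centre, should give the α-alkylated acid F6. Activation of F6 with isobutyl chloroformate and N-methylmorpholine at −15 °C gives the mixed carbonic anhydride F7 (not isolated). Reduction of F7 with NaBH4 in THF/MeOH, which spares the conjugated methyl ester, should give 25.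

Further compounds
F1 | step 15 | methyl (2E,6Z,9S,10E)-9-(2-hydroxyethyl)-2-[(3E)-4-iodopent-3-en-1-yl]-6,10,14-trimethylpentadeca-2,6,10,13-tetraenoate | CC(C)=CC/C=C(\C)[C@H](CCO)C/C=C(/C)CC/C=C(/C(=O)OC)CC/C=C(\C)I
F2 | step 15 | methyl (2E,6Z,9S,10E)-9-(2-iodoethyl)-2-[(3E)-4-iodopent-3-en-1-yl]-6,10,14-trimethylpentadeca-2,6,10,13-tetraenoate | CC(C)=CC/C=C(\C)[C@H](CCI)C/C=C(/C)CC/C=C(/C(=O)OC)CC/C=C(\C)I
F3 | step 15 | alkylzinc iodide from F2 (zinc on the terminal carbon of the ethyl arm) | CC(C)=CC/C=C(\C)[C@H](CC[Zn]I)C/C=C(/C)CC/C=C(/C(=O)OC)CC/C=C(\C)I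
F4 | step 14 | methyl (2E,6Z,9R,10E)-2-[(3E)-4-iodopent-3-en-1-yl]-6,10,14-trimethyl-9-{[(1-phenyl-1H-tetrazol-5-yl)sulfanyl]methyl}pentadeca-2,6,10,13-tetraenoate | CC(C)=CC/C=C(\C)[C@H](CSc1nnnn1-c1ccccc1)C/C=C(/C)CC/C=C(/C(=O)OC)CC/C=C(\C)I
F5 | step 14 | methyl (2E,6Z,9R,10E)-2-[(3E)-4-iodopent-3-en-1-yl]-6,10,14-trimethyl-9-{[(1-phenyl-1H-tetrazol-5-yl)sulfonyl]methyl}pentadeca-2,6,10,13-tetraenoate | CC(C)=CC/C=C(\C)[C@H](CS(=O)(=O)c1nnnn1-c1ccccc1)C/C=C(/C)CC/C=C(/C(=O)OC)CC/C=C(\C)I
F6 | step 11 | (2R,3E)-2-{(2Z,6E)-7-(methoxycarbonyl)-11-iodo-3-methyldodeca-2,6,10-trien-1-yl}-3,7-dimethylocta-3,6-dienoic acid (the free acid corresponding to imide 24) | CC(C)=CC/C=C(\C)[C@H](C(=O)O)C/C=C(/C)CC/C=C(/C(=O)OC)CC/C=C(\C)I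
F7 | step 11 | isobutyl carbonic mixed anhydride of acid F6 | CC(C)=CC/C=C(\C)[C@H](C(=O)OC(=O)OCC(C)C)C/C=C(/C)CC/C=C(/C(=O)OC)CC/C=C(\C)I
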